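**Retrosynthetic overview**

1. The target is an 8-hydroxy-5-methoxy-1,4-naphthoquinone. C2 lies next to the C1 carbonyl (peri to C8-OH), the C4 carbonyl is peri to C5-OMe, and C2 carries the only stereocentre, C1' (S), as its 3-methylbut-2-enoate. The strategy rests on reading the quinone ring (C1, C2, C3, C4, C4a, C8a) as terminal alkyne (C2–C3) + CO (C1) + carbene carbon (C4) on an unsymmetrical arene, with C1' propargylic.
2. Last disconnections: the ester C–O bond at C1' (Steglich, after double desilylation) and the quinone, obtained by oxidative demethylation of a 4-methoxy-1-naphthol ring.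
3. Ring formation: only one ring is built, the future quinone ring, by Dötz benzannulation of an aryl(methoxy)carbene complex of zerovalent chromium with an (S)-propargylic silyl ether (bonds C3–C4, C1–C2, C1–C8a). The benzenoid ring is bought.
4. Fragments: the carbene comes from 3-bromo-4-methoxyphenol (silyl ether, Br/Li exchange, Cr(CO)6, Me3OBF4). The alkyne comes from 4-methylpent-3-enoic acid (Weinreb amide, silyl ynone, asymmetric transfer hydrogenation that sets C1', O-silylation, C-desilylation).

Key step: step 8

Assumption: 3-bromo-4-methoxyphenol, 4-methylpent-3-enoic acid and lithium (trimethylsilyl)acetylide (THF solution) are taken as catalogue compounds. Atom numbers C1–C8a are those of the naphthoquinone, and C1' is the carbinol carbon. C1' is (S) in the alkyne, the naphthol and the target because O > sp or sp2 carbon > CH2 holds throughout. TBS = tert-butyldimethylsilyl.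

**Route**

Step 1
Reactants: 1 3-bromo-4-methoxyphenol
Product: 2 (3-bromo-4-methoxyphenoxy)(tert-butyl)dimethylsilane
Conditions: TBSCl, imidazole, DMF, rt
Reagents that add atoms: tert-butyldimethylsilyl chloride (TBSCl), CC(C)(C)[Si](C)(C)Cl
Why: O-silylation of a phenol (silyl ether protection) removes the acidic proton before lithiation and gives the future C8 oxygen a group different from the C5 methyl ether.

Step 2
Reactants: 2 (3-bromo-4-methoxyphenoxy)(tert-butyl)dimethylsilane; 3 chromium hexacarbonyl Cr(CO)6
Product: 6 pentacarbonyl{methoxy[2-methoxy-5-(tert-butyldimethylsilyloxy)phenyl]methylidene}chromium, via aryllithium 4 (not isolated), via lithium acylchromate 5 (not isolated)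
Conditions: n-BuLi, THF, −78 °C; Cr(CO)6, −78 °C → rt; solvent exchange; Me3OBF4, CH2Cl2, 0 °C → rt
Reagents that add atoms: trimethyloxonium tetrafluoroborate (Me3OBF4), C[O+](C)C.F[B-](F)(F)F
Why: Fischer carbene synthesis, in which bromine–lithium exchange, addition of the aryllithium to a CO ligand of zerovalent chromium and O-methylation of the acyl chromate by the hard oxonium salt follow one another, and the meta relation of Li and OTBS rules out silyl migration.

Step 3
Reactants: 7 4-methylpent-3-enoic acid
Product: 9 N-methoxy-N,4-dimethylpent-3-enamide, via acyl imidazole 8 (not isolated)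
Conditions: CDI, CH2Cl2, rt; then MeNHOMe·HCl, rt
Reagents that add atoms: N,O-dimethylhydroxylamine hydrochloride, CNOC.Cl
Why: Weinreb amide formation through the acyl imidazolide (amide coupling) runs near neutrality, so the β,γ-alkene should not move into conjugation.

Step 4
Reactants: 9 N-methoxy-N,4-dimethylpent-3-enamide; 10 lithium (trimethylsilyl)acetylide
Product: 12 6-methyl-1-(trimethylsilyl)hept-5-en-1-yn-3-one, via lithium hemiaminal chelate 11 (not isolated)
Conditions: LiC≡CSiMe3, THF, −78 → 0 °C; inverse quench into cold 1 M aq. HCl
Reagents that add atoms: none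
Why: Weinreb ketone synthesis, in which the chelated tetrahedral adduct keeps the carbonyl masked until the acidic quench, which also removes the liberated hydroxylamine as its salt before it can add to the ynone.

Step 5
Reactants: 12 6-methyl-1-(trimethylsilyl)hept-5-en-1-yn-3-one
Product: 13 (S)-6-methyl-1-(trimethylsilyl)hept-5-en-1-yn-3-ol
Conditions: Ru[(S,S)-TsNCHPhCHPhNH](η6-p-cymene) (1 mol%), i-PrOH, rt, no added base
Reagents that add atoms: none
Why: Noyori asymmetric transfer hydrogenation of an alkynyl ketone, in which the alkyne takes the place that the aryl group has in aryl ketones in the six-membered metal–ligand bifunctional transition state, so the (S,S)-catalyst should deliver hydride to the face that gives the (S)-carbinol, the future C1'.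

Step 6
Reactants: 13 (S)-6-methyl-1-(trimethylsilyl)hept-5-en-1-yn-3-ol
Product: 14 (S)-tert-butyldimethyl{[6-methyl-1-(trimethylsilyl)hept-5-en-1-yn-3-yl]oxy}silane
Conditions: TBSCl, imidazole, DMF, rt
Reagents that add atoms: tert-butyldimethylsilyl chloride (TBSCl), CC(C)(C)[Si](C)(C)Cl
Why: O-silylation of the secondary alcohol (silyl ether protection) takes place at oxygen, leaves the stereocentre untouched, gives the bulky propargylic ether that benzannulation tolerates and avoids handling the volatile free alkynol.

Step 7
Reactants: 14 (S)-tert-butyldimethyl{[6-methyl-1-(trimethylsilyl)hept-5-en-1-yn-3-yl]oxy}silane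
Product: 15 (S)-tert-butyldimethyl[(6-methylhept-5-en-1-yn-3-yl)oxy]silane
Conditions: K2CO3 (cat.), MeOH, rt
Reagents that add atoms: none
Why: Base-catalysed methanolysis of the alkynyl C–Si bond (protodesilylation) is selective because methoxide attacks the small SiMe3 group on the sp carbon and not the hindered secondary O-TBS group.

Step 8
Reactants: 6 pentacarbonyl{methoxy[2-methoxy-5-(tert-butyldimethylsilyloxy)phenyl]methylidene}chromium; 15 (S)-tert-butyldimethyl[(6-methylhept-5-en-1-yn-3-yl)oxy]silane
Product: 17 2-[(S)-1-(tert-butyldimethylsilyloxy)-4-methylpent-3-en-1-yl]-8-(tert-butyldimethylsilyloxy)-4,5-dimethoxynaphthalen-1-ol, via tricarbonylchromium naphthol complex 16 (not isolated)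
Conditions: 15 (1.5 equiv), degassed THF (0.05 M), 50 °C, Ar; then air, rt; filtration through Celite
Reagents that add atoms: none
Why: This is a Dötz benzannulation: thermal loss of one CO from the carbene complex of zerovalent chromium lets the alkyne bind and insert into the Cr=C bond (C3–C4) to give a vinylcarbene, and insertion of a second CO (C1–C2) gives a chromium-bound aryl vinylketene. The single new ring closes by 6π electrocyclisation of this ketene onto the only free ortho carbon of the arene (future C8a, bond C1–C8a), and tautomerisation gives the 4-methoxy-1-naphthol as its Cr(CO)3 complex, which air demetalates. The selectivity needed is the regiochemistry of alkyne insertion: as is general for terminal alkynes, the unsubstituted carbon bonds to the carbene carbon and the branched carbon carrying C1' ends next to the CO-derived C1, and because the carbene carbon sits ortho to OMe this places the side chain on C2 on the C8 side. No stereocentre is formed; C1' is a spectator under these neutral conditions and the planar-chiral diastereomers of the Cr(CO)3 complex converge on demetalation. THF and the bulky silyl ether are chosen because they should favour phenol formation over the cyclobutenone and indene channels of ortho-methoxyaryl complexes and suppress loss of the propargylic oxygen. The ring is born with a free C1-OH and a C4-OMe while both oxygens of the other ring stay capped, which is what later lets a mild oxidant pick this ring.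

Step 9
Reactants: 17 2-[(S)-1-(tert-butyldimethylsilyloxy)-4-methylpent-3-en-1-yl]-8-(tert-butyldimethylsilyloxy)-4,5-dimethoxynaphthalen-1-ol
Product: 18 2-[(S)-1-(tert-butyldimethylsilyloxy)-4-methylpent-3-en-1-yl]-8-(tert-butyldimethylsilyloxy)-5-methoxynaphthalene-1,4-dione
Conditions: (NH4)2Ce(NO3)6 (2.2 equiv), MeCN/H2O, 0 °C, 10 min, on freshly prepared 17
Reagents that add atoms: water, O
Why: Oxidative demethylation of a para-methoxyphenol by tetravalent cerium (two one-electron oxidations, addition of water at C4, loss of methanol) should take only the ring with the free C1-OH, since both oxygens of the C5/C8 ring are capped.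

Step 10
Reactants: 18 2-[(S)-1-(tert-butyldimethylsilyloxy)-4-methylpent-3-en-1-yl]-8-(tert-butyldimethylsilyloxy)-5-methoxynaphthalene-1,4-dione
Product: 19 8-hydroxy-2-[(S)-1-hydroxy-4-methylpent-3-en-1-yl]-5-methoxynaphthalene-1,4-dione
Conditions: HF·pyridine, pyridine, THF, 0 °C → rt
Reagents that add atoms: none
Why: Fluoride-mediated desilylation cleaves both the aryl and the secondary alkyl TBS ether, and buffered HF avoids the basic fluoride that quinones resent and the strong acid that would cyclise the hydroxy-prenyl side chain.

Step 11
Reactants: 19 8-hydroxy-2-[(S)-1-hydroxy-4-methylpent-3-en-1-yl]-5-methoxynaphthalene-1,4-dione; 20 3-methylbut-2-enoic acid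
Product: 21 (S)-1-(8-hydroxy-5-methoxy-1,4-dioxo-1,4-dihydronaphthalen-2-yl)-4-methylpent-3-en-1-yl 3-methylbut-2-enoate
Conditions: DCC, DMAP (cat.), CH2Cl2, 0 °C → rt
Reagents that add atoms: none
Why: Steglich esterification should acylate only the C1' hydroxyl because the C8-OH is tied up in a hydrogen bond to the C1 carbonyl and is a poor nucleophile, and acylation at oxygen retains the (S) configuration.

**Compound list**

1 | 3-bromo-4-methoxyphenol | COc1ccc(O)cc1Br | starting material
2 | (3-bromo-4-methoxyphenoxy)(tert-butyl)dimethylsilane | COc1ccc(O[Si](C)(C)C(C)(C)C)cc1Br | intermediate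
3 | chromium hexacarbonyl Cr(CO)6 | O=C=[Cr](=C=O)(=C=O)(=C=O)(=C=O)=C=O | starting material
4 | [2-methoxy-5-(tert-butyldimethylsilyloxy)phenyl]lithium | COc1ccc(O[Si](C)(C)C(C)(C)C)cc1[Li] | intermediate
5 | lithium pentacarbonyl{[2-methoxy-5-(tert-butyldimethylsilyloxy)phenyl](oxido)methylidene}chromate | COc1ccc(O[Si](C)(C)C(C)(C)C)cc1C([O-])=[Cr](=C=O)(=C=O)(=C=O)(=C=O)=C=O.[Li+] | intermediate
6 | pentacarbonyl{methoxy[2-methoxy-5-(tert-butyldimethylsilyloxy)phenyl]methylidene}chromium | COC(=[Cr](=C=O)(=C=O)(=C=O)(=C=O)=C=O)c1cc(O[Si](C)(C)C(C)(C)C)ccc1OC | intermediate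
7 | 4-methylpent-3-enoic acid | CC(C)=CCC(=O)O | starting material
8 | 1-(1H-imidazol-1-yl)-4-methylpent-3-en-1-one | CC(C)=CCC(=O)n1ccnc1 | intermediate
9 | N-methoxy-N,4-dimethylpent-3-enamide | CC(C)=CCC(=O)N(C)OC | intermediate
10 | lithium (trimethylsilyl)acetylide | C[Si](C)(C)C#C[Li] | starting material
11 | lithium alkoxide of the tetrahedral adduct of 9 and 10 (racemic at the new carbon) | CC(C)=CCC(O[Li])(C#C[Si](C)(C)C)N(C)OC | intermediate
12 | 6-methyl-1-(trimethylsilyl)hept-5-en-1-yn-3-one | CC(C)=CCC(=O)C#C[Si](C)(C)C | intermediate
13 | (S)-6-methyl-1-(trimethylsilyl)hept-5-en-1-yn-3-ol | C[Si](C)(C)C#C[C@H](CC=C(C)C)O | intermediate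
14 | (S)-tert-butyldimethyl{[6-methyl-1-(trimethylsilyl)hept-5-en-1-yn-3-yl]oxy}silane | C[Si](C)(C)C#C[C@H](CC=C(C)C)O[Si](C)(C)C(C)(C)C | intermediate
15 | (S)-tert-butyldimethyl[(6-methylhept-5-en-1-yn-3-yl)oxy]silane | C#C[C@H](CC=C(C)C)O[Si](C)(C)C(C)(C)C | intermediate
16 | tricarbonyl(η6-naphthol 17)chromium, Cr(CO)3 on the newly formed ring, mixture of planar diastereomers, written as ligand and Cr(CO)3 joined by a dot | COc1ccc(O[Si](C)(C)C(C)(C)C)c2c(O)c([C@H](CC=C(C)C)O[Si](C)(C)C(C)(C)C)cc(OC)c12.O=C=[Cr](=C=O)=C=O | intermediate
17 | 2-[(S)-1-(tert-butyldimethylsilyloxy)-4-methylpent-3-en-1-yl]-8-(tert-butyldimethylsilyloxy)-4,5-dimethoxynaphthalen-1-ol | COc1ccc(O[Si](C)(C)C(C)(C)C)c2c(O)c([C@H](CC=C(C)C)O[Si](C)(C)C(C)(C)C)cc(OC)c12 | intermediate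
18 | 2-[(S)-1-(tert-butyldimethylsilyloxy)-4-methylpent-3-en-1-yl]-8-(tert-butyldimethylsilyloxy)-5-methoxynaphthalene-1,4-dione | COc1ccc(O[Si](C)(C)C(C)(C)C)c2c1C(=O)C=C([C@H](CC=C(C)C)O[Si](C)(C)C(C)(C)C)C2=O | intermediate
19 | 8-hydroxy-2-[(S)-1-hydroxy-4-methylpent-3-en-1-yl]-5-methoxynaphthalene-1,4-dione | COc1ccc(O)c2c1C(=O)C=C([C@H](CC=C(C)C)O)C2=O | intermediate
20 | 3-methylbut-2-enoic acid | CC(C)=CC(=O)O | starting material
21 | (S)-1-(8-hydroxy-5-methoxy-1,4-dioxo-1,4-dihydronaphthalen-2-yl)-4-methylpent-3-en-1-yl 3-methylbut-2-enoate | COc1ccc(O)c2c1C(=O)C=C([C@H](CC=C(C)C)OC(=O)C=C(C)C)C2=O | target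

**Step count**

Total: 11 steps. Longest linear sequence: 9 steps (steps 3–11, from 4-methylpent-3-enoic acid).

**Steps most likely to fail**

1. Step 8. The chromium vinylketene of the ortho-methoxyaryl complex may close in the four-electron mode to a cyclobutenone (or drift to indene and furan products) instead of the six-electron closure, and the electron-rich free naphthol may be lost to air oxidation during demetalation. The fallback sets out from 6 and 15 and splits the event into two separate reactions. The two are first combined in acetonitrile at 60–70 °C, a medium in which the cyclobutenone channel should dominate, and the product is isolated as 4-methoxy-4-[2-methoxy-5-(tert-butyldimethylsilyloxy)phenyl]-2-[(S)-1-(tert-butyldimethylsilyloxy)-4-methylpent-3-en-1-yl]cyclobut-2-en-1-one F1 (both C4 epimers). F1 is then heated without metal in toluene at 110 °C under argon. Conrotatory ring opening with the methoxy group turning outward gives the free vinylketene with the aryl group cis to the ketene, and 6π closure and tautomerisation (Moore-type cyclobutenone-to-naphthol ring expansion) bring the route back at 17.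

2. Step 5. The basic ruthenium amide may move the skipped alkene into conjugation with the ynone, or facial discrimination between the alkyne and the allylic CH2 group may be insufficient. The fallback sets out from 12 and replaces catalytic hydrogen transfer in an alcohol by stoichiometric, aprotic reagent control. The reagent is (S)-Alpine-Borane (B-isopinocampheyl-9-BBN from (−)-α-pinene), used neat or in THF at rt and followed by ethanolamine work-up (Midland reduction through a boat-like six-membered transition state in which the slim alkyne takes the hindered position). The reagent from (+)-α-pinene gives (R)-alk-1-yn-3-ols, so this enantiomer should give the (S)-carbinol. The fallback comes back at 13 and makes no new compound (F0).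

3. Step 11. Acylation of the hindered carbinol next to the quinone may be slow, the activated acid may rearrange to the N-acylurea, and the phenol may be acylated in competition. The fallback sets out from 19 and gives up selective acylation. Both hydroxyls are acylated with excess 3-methylbut-2-enoyl chloride (pyridine, cat. DMAP, CH2Cl2, 0 °C) to give (S)-1-[5-methoxy-8-(3-methylbut-2-enoyloxy)-1,4-dioxo-1,4-dihydronaphthalen-2-yl]-4-methylpent-3-en-1-yl 3-methylbut-2-enoate F2. The activated aryl ester peri to the quinone carbonyl is then cleaved selectively by mild methanolysis (NaHCO3, MeOH/H2O, rt), which leaves the secondary alkyl ester and comes back at 21.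

**Further compounds**

F1 | step 8 | 4-methoxy-4-[2-methoxy-5-(tert-butyldimethylsilyloxy)phenyl]-2-[(S)-1-(tert-butyldimethylsilyloxy)-4-methylpent-3-en-1-yl]cyclobut-2-en-1-one (both C4 epimers) | COc1ccc(O[Si](C)(C)C(C)(C)C)cc1C1(OC)C=C([C@H](CC=C(C)C)O[Si](C)(C)C(C)(C)C)C1=O
F0 | step 5 | none | none
F2 | step 11 | (S)-1-[5-methoxy-8-(3-methylbut-2-enoyloxy)-1,4-dioxo-1,4-dihydronaphthalen-2-yl]-4-methylpent-3-en-1-yl 3-methylbut-2-enoate | COc1ccc(OC(=O)C=C(C)C)c2c1C(=O)C=C([C@H](CC=C(C)C)OC(=O)C=C(C)C)C2=O
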